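## Structural features

The target is an achiral, linear trimer: three fully substituted benzene rings joined by two CH2 bridges, with no ring fusion and no stereocentre, so no stereocentres stand next to each other. The central ring is a 2,4,6-trihydroxyphenyl propyl ketone whose two remaining ring carbons (C3 and C5) carry the bridges. Each outer ring has the bridge at C1, hydroxyls at C2 and C4 on either side of a butanoyl group at C3, a methyl at C5 and the only methoxy group at C6, para to the ketone and wedged between the methyl and the bridge carbon. The electron-rich diarylmethane bonds are the fragile element: ipso-protonation or ipso-acylation of one ring can expel the other as a stabilised benzylic cation, and the free polyphenols oxidise in air. The real difficulty is therefore regiochemical and chemoselective: three acyl groups have to be placed, and three oxygens on each outer ring told apart, without breaking either bridge. The key step uses the fact that, once both bridges are in place, each ring has exactly one unsubstituted carbon and that carbon bears butanoyl in the target; each new outer ketone then marks its two ortho oxygens (C2, C4) against the para one (C6) by chelation.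

## Logic of the disconnections

**14 to 13.** Four O–CH3 bonds, at C2 and C4 of both outer rings, are restored in the retrosynthetic sense. The reason is that the two oxygens flanking each outer ketone can be told from the third only once the ketone is there. The gain is that both outer rings become symmetric trimethyl ethers. The demand on the forward step is a Lewis-acid cleavage that removes only ethers able to chelate to a ketone and spares the para ether and the bridges.

**13 to 8 and 9.** Three aryl–C(=O) bonds are cut, one on each ring. They are cut here because the carbon concerned is the only unsubstituted position of its ring, so no regiochemical choice exists. The gain is the loss of all three ketones at once, leaving an acyl-free trimer and simple four-carbon acyl donors. The demand is that the acylation is run so that the acid-labile bridges survive, which is why the central phenols are masked as butanoates in the flask before any Lewis acid is added. The two outer acyl groups then come from 9 and the central one from a masking ester.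

**8 to 6.** A carboxyl carbon is added, in the retrosynthetic sense, to the one free carbon of the central ring. Without it the central nucleophile has three equivalent carbons and twofold benzylation can only be statistical. The gain is a nucleophile with exactly two reactive carbons. The demand is an ester hydrolysis and decarboxylation (through 7) that the air-sensitive, electron-rich trimer tolerates.

**6 to 5 and two molecules of 4.** Both aryl–CH2 bonds are cut on the central-ring side. The bridge carbon is left on the outer ring because three methoxy groups let the benzylic alcohol ionise under trace acid. The gain is two identical electrophiles and one small nucleophile. The demand is that the cation is captured by 5 faster than by the free ring position of another molecule of 4.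

**4 to 3 to 1.** The benzylic C–O function is traced back to an aldehyde and the aryl–CHO bond is cut. Since 1 has two equivalent free positions, formylation cannot give regioisomers, and the electron-poor iminium stage (2) prevents a second attack. The gain is a purchasable symmetric arene. The demand is clean monoformylation and acid-free handling of 4.

## Other disconnections considered

**Alternative 1:** The cut lies inside each outer ring: the C(OH)–CH and C(OSi)–C(CH3) bonds, with the C(OH)–C(CH2) bond broken and re-formed, so both outer benzene rings are built on a finished central ring. In the forward key step the bis(cyclobutenone) A1 is heated with the siloxyalkyne A2 (Danheiser benzannulation). Each four-membered ring opens to a vinylketene, adds A2 in a [2+2] step, opens again and closes by 6π electrocyclisation, giving A3 after tautomerisation.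
- In its favour: the three oxygens of each outer ring are formed already different (free OH, silyl ether, methyl ether), and the cascade is neutral and thermal, so no acid comes near a diarylmethane.
- Against it here: A1 is a 3-methoxycyclobutenone, a vinylogous ester that should open reluctantly; it must be made twice over on a tribenzyloxybenzene scaffold; both annulations must succeed in one molecule; and A3 still lacks all three butanoyl groups, so a threefold acylation, now with benzyl and silyl ethers under Lewis acid, still lies ahead.
- Comparison: on structure it is the better plan for oxygen differentiation, which the chosen route leaves to a late chelation-controlled cleavage. It is the equal of the chosen plan on site selectivity of the later acylation, since each ring again has one free carbon. On mechanism it replaces ionic aromatic substitution by pericyclic steps for ring construction only. On step economy it is clearly longer, because it builds two rings that the chosen plan buys.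

**Alternative 2:** The cut is at both CH2–outer-ring bonds, with the bridge carbons left on the central ring. In the forward key step NiBr2(dme) (divalent nickel precatalyst), a bipyridine ligand and zinc powder couple the bis(benzylic bromide) A4 with two equivalents of the aryl bromide A5. Benzylic radicals are captured by aryl–nickel species and reductive elimination gives the heptaacetate A6, which needs only deacetylation to reach 14.
- In its favour: it is fully convergent, every ring arrives with its ketone and oxygen pattern in place, and no Lewis or Brønsted acid is needed once the bridges exist.
- Against it here: the C–Br bond of A5 is flanked by an acetoxy and a methoxy group on an electron-rich ring, so oxidative addition should be slow. A4 is an ortho-acyloxybenzyl bromide prone to homocoupling, reduction and quinone-methide formation. Aryl acetates are not inert to low-valent nickel and zinc, and the coupling must succeed twice on one molecule.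
- Comparison: on structure it is the equal or the better of the chosen plan, since the halogen positions fix the regiochemistry. On mechanism it is the better plan for acid exposure of the bridges. On the endgame it is equal (one deprotection). On overall step economy it is worse, because A4 and A5 each need a separate multistep preparation in which the same ortho/para oxygen differentiation has to be solved on the monomer.

**Alternative 3:** The cut is in the central ring, between the butanoyl-bearing carbon and its neighbouring C–OH carbon, which opens that ring to the tetraketide ester A7. In the forward key step Mg(OMe)2 in methanol forms a chelated polyenolate; the methylene carbon between the C5 and C7 ketones attacks the ester carbon (Claisen-type closure), and loss of methoxide and enolisation give the aromatic ketone A8.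
- In its favour: the central ketone is present from the start, so neither a Fries step nor a blocking group is needed there, and the two benzyl groups are set by enolate alkylation and not by aromatic substitution.
- Against it here: A7 is a doubly α-branched poly-β-carbonyl chain that is long and regiochemically delicate to assemble. Aldol-type closure to a resorcylate and pyrone formation compete with the Claisen mode. A8 still needs two outer-ring acylations under Lewis acid with a free-phenol central ring, after which it joins the chosen route at 13.
- Comparison: on structure it is the better plan for the central ring and the equal of the chosen plan for the endgame, which is shared. On mechanism it exchanges one acid-mediated acylation for a base-mediated condensation but keeps the other two. On step economy it is worse, because it constructs a ring that the chosen plan buys.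

Key step: step 5

Remark: 2,4,6-trimethoxytoluene, methyl 2,4,6-trihydroxybenzoate, butanoyl chloride and butanoic anhydride are taken to be purchasable. The ring substitution patterns of all skeletons agree atom by atom with the target, so no structure needs correcting. Two design features go beyond the bare disconnection: a carboxyl blocking group on the central ring, and O-butanoylation in the flask before the Lewis acid.

Remark on the acyl balance of step 5: 8 + 3 butanoic anhydride + 2 butanoyl chloride (9) + 2 methanol should give 13 + 3 butanoic acid + 2 methyl butanoate + 2 HCl. The anhydride supplies the three masking esters, one of which ends on carbon by Fries rearrangement. Compound 9 supplies the two outer ketones, and its third equivalent is a working excess.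

## Route

Step 1
Reactants: 1 2,4,6-trimethoxytoluene
Product: 3 2,4,6-trimethoxy-3-methylbenzaldehyde, via aryl iminium salt 2 (not isolated)
Conditions: POCl3 (1.2 equiv), DMF, 0 °C → 60 °C; then ice, aq. NaOH to pH 8
Reagents that add atoms: N,N-dimethylformamide, CN(C)C=O; water, O
Why: Vilsmeier–Haack formylation; the chloroiminium ion attacks one of the two equivalent ring CH positions of the strongly activated arene, the electron-poor iminium 2 stops a second formylation, and aqueous base hydrolyses it to 3.

Step 2
Reactants: 3 2,4,6-trimethoxy-3-methylbenzaldehyde
Product: 4 (2,4,6-trimethoxy-3-methylphenyl)methanol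
Conditions: NaBH4, MeOH/THF, 0 °C → rt; H2O quench, no acid
Reagents that add atoms: none
Why: Borohydride reduction of an aryl aldehyde; the neutral to basic work-up avoids ionising the very acid-labile trimethoxybenzylic alcohol, which is used promptly.

Step 3
Reactants: 4 (2,4,6-trimethoxy-3-methylphenyl)methanol (2.5 equiv); 5 methyl 2,4,6-trihydroxybenzoate
Product: 6 methyl 2,4,6-trihydroxy-3,5-bis[(2,4,6-trimethoxy-3-methylphenyl)methyl]benzoate
Conditions: TsOH·H2O (10 mol %), MeCN, 0 °C → rt, slow addition of 4; aq. NaHCO3
Reagents that add atoms: none
Why: Acid-catalysed Friedel–Crafts benzylation; 4 ionises to a trimethoxybenzyl cation that is captured at the two free ring carbons of 5 while the ester blocks the third, the kind of exhaustive double C-benzylation known for acylphloroglucinols. Slow addition keeps the cation source dilute so that it alkylates 5 and not its own free ring position, and non-phenolic oligomers of 4 are easy to separate from phenolic 6.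

Step 4
Reactants: 6 methyl 2,4,6-trihydroxy-3,5-bis[(2,4,6-trimethoxy-3-methylphenyl)methyl]benzoate
Product: 8 2,4-bis[(2,4,6-trimethoxy-3-methylphenyl)methyl]benzene-1,3,5-triol, via carboxylic acid 7 (not isolated)
Conditions: KOH, H2O/MeOH, reflux, Ar; then aq. HCl to pH 4, 50 °C
Reagents that add atoms: none
Why: Saponification followed by protodecarboxylation of a 2,4,6-trihydroxybenzoic acid (a vinylogous β-keto acid that loses CO2 after ipso-protonation), the classical removal of a carboxyl blocking group from a phloroglucinol. The trimethoxyaryl rings cannot tautomerise, so the bridges should not scramble in alkali, and exclusion of air protects the phenolate.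

Step 5
Reactants: 8 2,4-bis[(2,4,6-trimethoxy-3-methylphenyl)methyl]benzene-1,3,5-triol; 9 butanoyl chloride (3 equiv)
Product: 13 1-{2,4,6-trihydroxy-3,5-bis[(3-butanoyl-2,4,6-trimethoxy-5-methylphenyl)methyl]phenyl}butan-1-one, via central tris-butanoate 10 (not isolated), via diketone tris-butanoate 11 (not isolated), via Fries ketone bis-butanoate 12 (not isolated)
Conditions: (a) butanoic anhydride (3.3 equiv), pyridine (4 equiv), DMAP (5 mol %), CH2Cl2, 0 °C → rt, Ar; volatiles removed in vacuo with toluene; (b) 9 (3 equiv), AlCl3 (about 10 equiv), PhNO2, −10 °C → rt, then 40 °C; ice/1 M HCl; (c) K2CO3, MeOH, 0 °C → rt, Ar; dil. HCl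
Reagents that add atoms: butanoic anhydride, CCCC(=O)OC(=O)CCC
Why: DMAP-catalysed acyl transfer from butanoic anhydride first turns the three central phenols into butanoates (10), so that the central ring is no longer basic and neither ipso-protonation nor ipso-acylation can expel a trimethoxybenzyl-type cation. AlCl3, used in large excess because residual butanoate and every carbonyl bind it, then ionises 9, and the acylium ion attacks the single CH of each outer ring, ortho to two methoxy groups and para to the third, in an ordinary Friedel–Crafts acylation through a σ-complex (11); each new ketone, held as its aluminium complex, deactivates its ring against further substitution. On warming, the Lewis acid ionises a butanoate next to the last free central carbon and the acylium ion is returned to that carbon (Fries rearrangement, ortho mode) to give the aluminium-chelated ortho-hydroxy ketone 12, and mild methanolysis of the two leftover esters releases 13. Of the three new aryl–carbonyl bonds, the two on the outer rings thus come from 9 and the one on the central ring from an anhydride-derived ester. The closest known reactions are the Friedel–Crafts acylation of phloroglucinol trimethyl ethers and the Fries rearrangement of phloroglucinol esters. No ring is closed and no stereocentre is formed. Site selectivity needs no control element because each ring offers exactly one unsubstituted carbon; what the step does need is survival of the two bridges and of the ether para to each new ketone, which the ester masking, the order of events (outer rings cold, Fries last) and the lowest workable temperature are meant to secure. Any ortho ether that AlCl3 cleaves next to a new ketone is one that step 6 removes anyway, so such material should converge on 14.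

Step 6
Reactants: 13 1-{2,4,6-trihydroxy-3,5-bis[(3-butanoyl-2,4,6-trimethoxy-5-methylphenyl)methyl]phenyl}butan-1-one
Product: 14 1-{3,5-bis[(3-butanoyl-2,4-dihydroxy-6-methoxy-5-methylphenyl)methyl]-2,4,6-trihydroxyphenyl}butan-1-one
Conditions: BCl3 (1 M in CH2Cl2, about 12 equiv), CH2Cl2, −78 °C → rt; then MeOH, H2O
Reagents that add atoms: none
Why: Chelation-directed ether cleavage; BCl3 bridges each outer ketone oxygen and a flanking methoxy oxygen in a six-membered chelate and chloride removes that methyl group, first on one side and then on the other. The methoxy group para to the ketone cannot chelate and should remain. The central phenols are held as aryloxyboron species and are set free again on methanolic work-up.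

## Compound list

1 | 2,4,6-trimethoxytoluene (1,3,5-trimethoxy-2-methylbenzene) | COc1cc(OC)c(C)c(OC)c1 | starting material
2 | N-[(2,4,6-trimethoxy-3-methylphenyl)methylidene]-N-methylmethanaminium dichlorophosphate | COc1cc(OC)c(C)c(OC)c1C=[N+](C)C.[O-]P(=O)(Cl)Cl | intermediate (not isolated)
3 | 2,4,6-trimethoxy-3-methylbenzaldehyde | COc1cc(OC)c(C)c(OC)c1C=O | intermediate
4 | (2,4,6-trimethoxy-3-methylphenyl)methanol | COc1cc(OC)c(C)c(OC)c1CO | intermediate
5 | methyl 2,4,6-trihydroxybenzoate | COC(=O)c1c(O)cc(O)cc1O | starting material
6 | methyl 2,4,6-trihydroxy-3,5-bis[(2,4,6-trimethoxy-3-methylphenyl)methyl]benzoate | COC(=O)c1c(O)c(Cc2c(OC)cc(OC)c(C)c2OC)c(O)c(Cc2c(OC)cc(OC)c(C)c2OC)c1O | intermediate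
7 | 2,4,6-trihydroxy-3,5-bis[(2,4,6-trimethoxy-3-methylphenyl)methyl]benzoic acid | OC(=O)c1c(O)c(Cc2c(OC)cc(OC)c(C)c2OC)c(O)c(Cc2c(OC)cc(OC)c(C)c2OC)c1O | intermediate (not isolated)
8 | 2,4-bis[(2,4,6-trimethoxy-3-methylphenyl)methyl]benzene-1,3,5-triol | Oc1cc(O)c(Cc2c(OC)cc(OC)c(C)c2OC)c(O)c1Cc1c(OC)cc(OC)c(C)c1OC | intermediate
9 | butanoyl chloride | CCCC(Cl)=O | starting material
10 | 2,4-bis[(2,4,6-trimethoxy-3-methylphenyl)methyl]benzene-1,3,5-triyl tributanoate | CCCC(=O)Oc1cc(OC(=O)CCC)c(Cc2c(OC)cc(OC)c(C)c2OC)c(OC(=O)CCC)c1Cc1c(OC)cc(OC)c(C)c1OC | intermediate (not isolated)
11 | 2,4-bis[(3-butanoyl-2,4,6-trimethoxy-5-methylphenyl)methyl]benzene-1,3,5-triyl tributanoate | CCCC(=O)Oc1cc(OC(=O)CCC)c(Cc2c(OC)c(C(=O)CCC)c(OC)c(C)c2OC)c(OC(=O)CCC)c1Cc1c(OC)c(C(=O)CCC)c(OC)c(C)c1OC | intermediate (not isolated)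
12 | 4-butanoyl-5-hydroxy-2,6-bis[(3-butanoyl-2,4,6-trimethoxy-5-methylphenyl)methyl]-1,3-phenylene dibutanoate | CCCC(=O)c1c(O)c(Cc2c(OC)c(C(=O)CCC)c(OC)c(C)c2OC)c(OC(=O)CCC)c(Cc2c(OC)c(C(=O)CCC)c(OC)c(C)c2OC)c1OC(=O)CCC | intermediate (not isolated)
13 | 1-{2,4,6-trihydroxy-3,5-bis[(3-butanoyl-2,4,6-trimethoxy-5-methylphenyl)methyl]phenyl}butan-1-one | CCCC(=O)c1c(O)c(Cc2c(OC)c(C(=O)CCC)c(OC)c(C)c2OC)c(O)c(Cc2c(OC)c(C(=O)CCC)c(OC)c(C)c2OC)c1O | intermediate
14 | 1-{3,5-bis[(3-butanoyl-2,4-dihydroxy-6-methoxy-5-methylphenyl)methyl]-2,4,6-trihydroxyphenyl}butan-1-one | CCCC(=O)c1c(O)c(Cc2c(O)c(C(=O)CCC)c(O)c(C)c2OC)c(O)c(Cc2c(O)c(C(=O)CCC)c(O)c(C)c2OC)c1O | target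

## Step count and least certain steps

Total step count: 6. Longest linear sequence: 6 steps (1 to 14); 5 enters at step 3 and 9 at step 5.

**Step 5 (key step).** The most likely failure is fragmentation of the benzylic C–aryl bonds, or loss of the ether para to a new ketone, during the warm Fries stage, because that stage needs the strongest acid for the longest time. Fallback: the three acylations are no longer asked of one flask. Setting out from 8, stages (a) and (b) are run as above but quenched at 0 °C before any warming, so that 11 is isolated. Methanolysis (K2CO3, MeOH) strips its three butanoates to 2,4-bis[(3-butanoyl-2,4,6-trimethoxy-5-methylphenyl)methyl]benzene-1,3,5-triol F1. The central ring alone is then C-acylated directly as its aluminium phenoxide (9, AlCl3, CH2Cl2/PhNO2, 0 °C → rt), a reaction of a free phloroglucinol ring that needs neither a Fries step nor heat, at a stage where both outer rings are already deactivated ketones. This returns to the route at 13.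

**Step 3.** The most likely failure is self-alkylation and oligomerisation of 4 through its own free ring position, with the second benzylation of 5 left incomplete, because the ester lowers the nucleophilicity of 5 towards that of the trimethoxyarene ring. Fallback: the blocking group is given up in favour of nucleophilicity. Setting out from 4 (2 equiv), benzene-1,3,5-triol F2 is benzylated directly with the same catalyst. The ester-free ring should outrun self-alkylation, at the price of a statistical mixture of mono-, bis- and tris-benzylated products that must be separated, with the mono-adduct recycled. The bis-adduct is 8 itself, so the fallback returns at 8 and replaces steps 3 and 4.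

**Step 4.** The most likely failure is incomplete saponification of the hindered, doubly hydrogen-bonded ester, with oxidative degradation of the polyphenolate during prolonged heating in alkali. Fallback: the ester is avoided altogether. Setting out from 4, 2,4,6-trihydroxybenzoic acid F3 is benzylated twice under the conditions of step 3 to give 7 directly. Compound 7 should lose CO2 on gentle warming in wet dioxane at about pH 4 to 5 without any alkali, returning to the route at 8.

**Step 6.** The most likely failure is erosion of chemoselectivity: either stalling after the first ortho ether of a ring, or, when pushed with more reagent and time, attack on the twisted para ether and acid fragmentation of the bridges. The three free central phenols aggravate this by consuming BCl3 and liberating HCl. Fallback: the order of methanolysis and demethylation is exchanged. Setting out from 12 (isolated by leaving out stage (c) of step 5), BCl3 is applied while the central ring still carries two butanoates and only one, ketone-chelated, phenol. This should give 4-butanoyl-5-hydroxy-2,6-bis[(3-butanoyl-2,4-dihydroxy-6-methoxy-5-methylphenyl)methyl]-1,3-phenylene dibutanoate F4, and K2CO3/MeOH then releases 14.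

## Further compounds

F1 | step 5 | 2,4-bis[(3-butanoyl-2,4,6-trimethoxy-5-methylphenyl)methyl]benzene-1,3,5-triol | Oc1cc(O)c(Cc2c(OC)c(C(=O)CCC)c(OC)c(C)c2OC)c(O)c1Cc1c(OC)c(C(=O)CCC)c(OC)c(C)c1OC
F2 | step 3 | benzene-1,3,5-triol (phloroglucinol, purchased) | Oc1cc(O)cc(O)c1
F3 | step 4 | 2,4,6-trihydroxybenzoic acid (purchased) | OC(=O)c1c(O)cc(O)cc1O
F4 | step 6 | 4-butanoyl-5-hydroxy-2,6-bis[(3-butanoyl-2,4-dihydroxy-6-methoxy-5-methylphenyl)methyl]-1,3-phenylene dibutanoate | CCCC(=O)c1c(O)c(Cc2c(O)c(C(=O)CCC)c(O)c(C)c2OC)c(OC(=O)CCC)c(Cc2c(O)c(C(=O)CCC)c(O)c(C)c2OC)c1OC(=O)CCC
A1 | alternative 1 | 4,4'-{[2,4,6-tris(benzyloxy)-1,3-phenylene]bis(methylene)}bis(3-methoxy-2-methylcyclobut-2-en-1-one), mixture of diastereomers | O=C1C(C)=C(OC)C1Cc1c(OCc2ccccc2)cc(OCc2ccccc2)c(CC2C(=O)C(C)=C2OC)c1OCc1ccccc1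
A2 | alternative 1 | (ethynyloxy)tri(propan-2-yl)silane | C#CO[Si](C(C)C)(C(C)C)C(C)C
A3 | alternative 1 | 2,2'-{[2,4,6-tris(benzyloxy)-1,3-phenylene]bis(methylene)}bis{3-methoxy-4-methyl-5-[tri(propan-2-yl)silyloxy]phenol} | COc1c(C)c(O[Si](C(C)C)(C(C)C)C(C)C)cc(O)c1Cc1c(OCc2ccccc2)cc(OCc2ccccc2)c(Cc2c(O)cc(O[Si](C(C)C)(C(C)C)C(C)C)c(C)c2OC)c1OCc1ccccc1
A4 | alternative 2 | 2,4-bis(bromomethyl)-6-butanoylbenzene-1,3,5-triyl triacetate | CCCC(=O)c1c(OC(C)=O)c(CBr)c(OC(C)=O)c(CBr)c1OC(C)=O
A5 | alternative 2 | 4-bromo-2-butanoyl-5-methoxy-6-methyl-1,3-phenylene diacetate | CCCC(=O)c1c(OC(C)=O)c(Br)c(OC)c(C)c1OC(C)=O
A6 | alternative 2 | heptaacetate of 14 (all seven phenols acetylated) | CCCC(=O)c1c(OC(C)=O)c(Cc2c(OC(C)=O)c(C(=O)CCC)c(OC(C)=O)c(C)c2OC)c(OC(C)=O)c(Cc2c(OC(C)=O)c(C(=O)CCC)c(OC(C)=O)c(C)c2OC)c1OC(C)=O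
A7 | alternative 3 | methyl 3,5,7-trioxo-2,4-bis[(2,4,6-trimethoxy-3-methylphenyl)methyl]decanoate, mixture of stereoisomers and tautomers | COC(=O)C(Cc1c(OC)cc(OC)c(C)c1OC)C(=O)C(Cc1c(OC)cc(OC)c(C)c1OC)C(=O)CC(=O)CCC
A8 | alternative 3 | 1-{2,4,6-trihydroxy-3,5-bis[(2,4,6-trimethoxy-3-methylphenyl)methyl]phenyl}butan-1-one | CCCC(=O)c1c(O)c(Cc2c(OC)cc(OC)c(C)c2OC)c(O)c(Cc2c(OC)cc(OC)c(C)c2OC)c1O
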